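Every share of the charge stands in some entry of a ledger, and at the start there is a single entry, substrate. Substrate is the limiting reagent, since target and released group both come out of it, and fractions of that charge are used throughout.

| setting | maple | oak | flask |
|---|---|---|---|
| substrate | 0.12 M | 0.12 M | 0.12 M |
| temperature | 35 °C | 30 °C | 35 °C |
| remark | the very flask that is asked about, followed so far | run made earlier |  |
| time |  |  | 50 min |

| maple: time / min | maple: target / % | oak: time / min | oak: target / % |
|---|---|---|---|
| 2.50 | 32.5 | 2.50 | 18.8 |
| 6.00 | 49.5 | 6.00 | 38.4 |
| 12.0 | 51.5 | 12.0 | 49.1 |
| 30.0 | 35.5 | 30.0 | 45.1 |

(standard deviation of a reading: 0.5 percentage points)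

- autumn: change nothing and wait 1.5 h more
- dawn: at 50 min add substrate, 50.0 % of the amount charged, then wait 1.5 h
- summer: at 50 min take out 90 % of the released group then present, then wait 1.5 h
- dusk: at 50 min raise the temperature by 10 K, then wait 1.5 h

- the volume of additions can be left aside

* target, in percent of the substrate first charged, at 50 min
* the remedy with the largest gain of target, or "none" below 2 percentage points (autumn / dawn / summer / dusk / none)
* target present, in percent of the substrate first charged, after summer
* target present, in percent of the substrate first charged, after dusk

The flask, followed so far as the maple run, moves 32.5 % of its charge into the target entry by 2.50 min, which is 0.130 min⁻¹. Between 12.0 min and 30.0 min the same entry falls at 0.00889 min⁻¹. The early rise is faster than that late net fall, but the sign has turned, so a loss has overtaken the making. The oak run at 30 °C climbs slower than maple and fades too, from 49.1 % to 45.1 % over the same interval. At 30.0 min the maple ledger holds 64.5 % outside the target entry, and the readings, which are of target, do not split that between substrate and a lost form.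

My own reckoning takes the loss as a meeting of target with released group, which leave substrate one for one. With further making from substrate left aside as an approximation, the fall goes with the square of the target fraction, and the reciprocal of that fraction climbs steadily. The maple readings give 0.0486 min⁻¹ for the fade rate, the gain per minute in the reciprocal of the target fraction. This is the line to watch on a repeat. Carried from 30.0 min to 50 min, it puts target at 26.4 %. Waiting 1.5 h more is reckoned at 12.3 %, so by this estimate autumn loses target.

The forecast gave 24.5 % at 50 min, none as the best remedy, 4 % after summer and 1 % after dusk, holding that “Nothing beats the present 24.5 after 1.5 h”.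

The flask gives 25.2 % at 50 min, which is 1.2 percentage points below my reckoning; the answer to best is none, and target stands at 23.9 % after summer and 4.84 % after dusk. The books close at that time with substrate 5.87 %, target 25.2 % and side product 68.9 %.

    substrate ⇌ target + released group (K = 0.162 M, k = 0.00281 s⁻¹, Ea = 97.0 kJ mol⁻¹, ΔH = −19.0 kJ mol⁻¹)
    target + released group → side product (k = 0.0129 L mol⁻¹ s⁻¹, Ea = 71.0 kJ mol⁻¹)
    (constants at 35 °C)

Restarted from 25.2 %, the fade rate reckons 18.4 % for the same flask read at 80 min, which holds 16.7 %.

The numbers in the tables stem from a simulated flask with constants of no real substance; the scatter is artificial.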